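**Retrosynthetic overview**

- The strategy rests on the 1,4-benzoquinone ring: C1 and C4 are the carbonyl carbons, C2 alone carries a carbon substituent (the furan α-carbon), and C3, C5 and C6 are CH. This maps onto one CO ligand (C1), a terminal alkyne (C2–C3), a carbene carbon (C4) and a vinyl unit (C5–C6).
- The quinone is disconnected to a 4-methoxyphenyl trimethylsilyl ether. That ether is disconnected by Dötz benzannulation to the (R)-ethynylfuran isovalerate and (CO)5Cr=C(OMe)CH=CHSiMe3.
- The ethynylfuran ester comes from acylation, alkyne desilylation and CBS reduction of a 3-furyl ketone. The ketone comes from a 3-furyllithium and the Weinreb amide of 4-methylpent-3-enoic acid, and the alkyne from 4-bromofuran-2-carbaldehyde by Ohira–Bestmann homologation.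
- The carbene complex comes from (E)-(2-bromovinyl)trimethylsilane, Cr(CO)6 and Me3OBF4.
- Ring order: the furan is bought intact and the six-membered ring is the only ring formed (step 9). The single stereocentre is set by the CBS reduction (step 5).

Key step: step 9

Remark: the aryl trimethylsilyl ether from the key step is hydrolytically labile, so it is assumed to be carried into the oxidation after filtration only, without chromatography.

**Route**

Step 1
Reactants: 1 4-bromofuran-2-carbaldehyde
Product: 2 4-bromo-2-ethynylfuran
Conditions: dimethyl (1-diazo-2-oxopropyl)phosphonate (1.2 equiv), K2CO3, MeOH, 0 °C → rt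
Reagents that add atoms: dimethyl (1-diazo-2-oxopropyl)phosphonate (Ohira–Bestmann reagent), COP(=O)(OC)C(=[N+]=[N-])C(C)=O
Why: Ohira–Bestmann (Seyferth–Gilbert) homologation, in which the diazomethylphosphonate anion released by methanolysis adds to the aldehyde and loss of phosphate and N2 with 1,2-hydrogen shift should give the terminal alkyne, the ring bromide being inert to K2CO3/MeOH.

Step 2
Reactants: 2 4-bromo-2-ethynylfuran
Product: 4 [(4-bromofuran-2-yl)ethynyl]trimethylsilane, via lithium acetylide 3 (not isolated)
Conditions: LiN(SiMe3)2 (1.05 equiv), THF, −78 °C; Me3SiCl, −78 → 0 °C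
Reagents that add atoms: chlorotrimethylsilane, C[Si](C)(C)Cl
Why: Alkyne C-silylation, in which the amide base removes only the acetylenic proton (far more acidic than the furan C–H, and no bromine–lithium exchange with an amide base) and the acetylide is trapped on silicon.

Step 3
Reactants: 5 4-methylpent-3-enoic acid
Product: 7 N-methoxy-N,4-dimethylpent-3-enamide, via acyl imidazole 6 (not isolated)
Conditions: 1,1'-carbonyldiimidazole, CH2Cl2, 0 °C → rt; MeNH(OMe)·HCl, rt
Reagents that add atoms: N,O-dimethylhydroxylamine hydrochloride, CNOC.Cl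
Why: Weinreb amide formation through the acyl imidazole under near-neutral conditions, which should leave the β,γ-alkene out of conjugation.

Step 4
Reactants: 4 [(4-bromofuran-2-yl)ethynyl]trimethylsilane; 7 N-methoxy-N,4-dimethylpent-3-enamide
Product: 10 4-methyl-1-{5-[(trimethylsilyl)ethynyl]furan-3-yl}pent-3-en-1-one, via 3-furyllithium 8 (not isolated), via lithium hemiaminal chelate 9 (not isolated)
Conditions: 4, n-BuLi (1.0 equiv), THF, −78 °C; 7, −78 °C; AcOH/THF quench at −78 °C
Reagents that add atoms: none
Why: Bromine–lithium exchange followed by Weinreb ketone synthesis, in which the chelated tetrahedral adduct survives until the cold acidic quench, so that over-addition and base-mediated migration of the alkene into conjugation are avoided.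

Step 5
Reactants: 10 4-methyl-1-{5-[(trimethylsilyl)ethynyl]furan-3-yl}pent-3-en-1-one
Product: 12 (1R)-4-methyl-1-{5-[(trimethylsilyl)ethynyl]furan-3-yl}pent-3-en-1-ol, via catechol borate ester 11 (not isolated)
Conditions: (S)-2-methyl-CBS-oxazaborolidine (15 mol%), catecholborane (1.8 equiv), toluene, −78 °C; MeOH, then aqueous NaHCO3
Reagents that add atoms: none
Why: CBS reduction, in which the (S)-oxazaborolidine binds the ketone with the furyl group as the large substituent and delivers hydride to the Si face (the sense that turns acetophenone into (R)-1-phenylethanol), which should set the (R)-carbinol, while catecholborane at −78 °C leaves the alkene and the silylalkyne alone.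

Step 6
Reactants: 12 (1R)-4-methyl-1-{5-[(trimethylsilyl)ethynyl]furan-3-yl}pent-3-en-1-ol
Product: 13 (1R)-1-(5-ethynylfuran-3-yl)-4-methylpent-3-en-1-ol
Conditions: K2CO3 (0.2 equiv), MeOH, 0 °C
Reagents that add atoms: none
Why: Methoxide-catalysed protodesilylation of the alkynylsilane, run before the ester is installed so that no ester is exposed to methanolysis, with the carbinol centre untouched.

Step 7
Reactants: 13 (1R)-1-(5-ethynylfuran-3-yl)-4-methylpent-3-en-1-ol
Product: 14 (1R)-1-(5-ethynylfuran-3-yl)-4-methylpent-3-enyl 3-methylbutanoate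
Conditions: 3-methylbutanoyl chloride, pyridine, DMAP (cat.), CH2Cl2, 0 °C
Reagents that add atoms: 3-methylbutanoyl chloride, CC(C)CC(Cl)=O
Why: DMAP-catalysed O-acylation, which does not break the C–O bond of the carbinol and so retains the (R) configuration.

Step 8
Reactants: 15 (E)-(2-bromovinyl)trimethylsilane; 16 hexacarbonylchromium
Product: 19 pentacarbonyl[(E)-1-methoxy-3-(trimethylsilyl)prop-2-enylidene]chromium, via silylvinyllithium 17 (not isolated), via lithium acylchromate 18 (not isolated)
Conditions: 15, t-BuLi (2 equiv), Et2O, −78 °C; Cr(CO)6, Et2O, −78 °C → rt; Me3OBF4, CH2Cl2/H2O, 0 °C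
Reagents that add atoms: trimethyloxonium tetrafluoroborate, C[O+](C)C.F[B-](F)(F)F
Why: Fischer carbene synthesis, in which the vinyllithium (formed with retention of the E geometry) adds to a CO ligand and the resulting acylate is O-methylated by the oxonium salt.

Step 9
Reactants: 14 (1R)-1-(5-ethynylfuran-3-yl)-4-methylpent-3-enyl 3-methylbutanoate; 19 pentacarbonyl[(E)-1-methoxy-3-(trimethylsilyl)prop-2-enylidene]chromium
Product: 21 (1R)-1-{5-[5-methoxy-2-(trimethylsilyloxy)phenyl]furan-3-yl}-4-methylpent-3-enyl 3-methylbutanoate, via silyl cyclohexadienone 20 (not isolated)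
Conditions: 19 (1.3 equiv), THF (0.05 M, degassed), 50 °C, Ar; then air, rt, filtration through Celite
Reagents that add atoms: none
Why: Dötz benzannulation: loss of one CO from 19 frees a site on zerovalent chromium, the alkyne of 14 inserts into the Cr=C bond with its CH terminus bonding to the carbene carbon, and insertion of a second CO ligand gives a chromium-bound dienylketene. The six-membered ring closes by 6π-electrocyclisation of this ketene (bond between the ketene carbon and the silyl-bearing vinyl carbon) to dienone 20, whose Me3Si group then moves from C6 to the carbonyl oxygen, so that aromatisation gives the silyl ether with hydrogen at the former silyl position. The closest known reaction type is the benzannulation of alkenyl(methoxy)carbene complexes of chromium with terminal arylacetylenes, including β-silylvinyl complexes used as stable equivalents of the parent vinyl complex. No stereocentre is formed: the transient C6 centre of 20 is lost on aromatisation and the (R)-carbinol centre is remote from all bond-forming events. The step needs regioselective alkyne insertion, which the size difference between the furyl group and hydrogen secures (furyl ends ortho to the oxygen derived from CO), and phenol formation over five-membered ring by-products, which the alkenyl carbene substituent and THF as solvent favour. The prenyl alkene and the ester are not expected to react with the carbene at 50 °C.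

Step 10
Reactants: 21 (1R)-1-{5-[5-methoxy-2-(trimethylsilyloxy)phenyl]furan-3-yl}-4-methylpent-3-enyl 3-methylbutanoate
Product: 23 (1R)-1-[5-(3,6-dioxocyclohexa-1,4-dien-1-yl)furan-3-yl]-4-methylpent-3-enyl 3-methylbutanoate, via methoxyphenol 22 (not isolated)
Conditions: (NH4)2Ce(NO3)6 (2.5 equiv), MeCN/H2O (4:1), 0 °C, 15 min
Reagents that add atoms: water, O
Why: Oxidative demethylation by tetravalent cerium, in which the silyl ether is hydrolysed in the acidic aqueous medium, the 4-methoxyphenol is oxidised by two one-electron steps, and water adds at the methoxy-bearing carbon with loss of methanol to give the 1,4-benzoquinone faster than the furan or the alkene should be oxidised at 0 °C.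

**Compound list**

1 | 4-bromofuran-2-carbaldehyde | O=Cc1cc(Br)co1 | starting material
2 | 4-bromo-2-ethynylfuran | C#Cc1cc(Br)co1 | intermediate
3 | lithium (4-bromofuran-2-yl)acetylide | [Li]C#Cc1cc(Br)co1 | intermediate (not isolated)
4 | [(4-bromofuran-2-yl)ethynyl]trimethylsilane | C[Si](C)(C)C#Cc1cc(Br)co1 | intermediate
5 | 4-methylpent-3-enoic acid | CC(C)=CCC(O)=O | starting material
6 | 1-(imidazol-1-yl)-4-methylpent-3-en-1-one | CC(C)=CCC(=O)n1ccnc1 | intermediate (not isolated)
7 | N-methoxy-N,4-dimethylpent-3-enamide | CC(C)=CCC(=O)N(C)OC | intermediate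
8 | {5-[(trimethylsilyl)ethynyl]furan-3-yl}lithium | [Li]c1coc(C#C[Si](C)(C)C)c1 | intermediate (not isolated)
9 | lithium 1-[methoxy(methyl)amino]-4-methyl-1-{5-[(trimethylsilyl)ethynyl]furan-3-yl}pent-3-en-1-olate (racemic at C1) | CC(C)=CCC(O[Li])(N(C)OC)c1coc(C#C[Si](C)(C)C)c1 | intermediate (not isolated)
10 | 4-methyl-1-{5-[(trimethylsilyl)ethynyl]furan-3-yl}pent-3-en-1-one | CC(C)=CCC(=O)c1coc(C#C[Si](C)(C)C)c1 | intermediate
11 | 2-{[(1R)-4-methyl-1-{5-[(trimethylsilyl)ethynyl]furan-3-yl}pent-3-en-1-yl]oxy}-1,3,2-benzodioxaborole | CC(C)=CC[C@@H](OB1Oc2ccccc2O1)c1coc(C#C[Si](C)(C)C)c1 | intermediate (not isolated)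
12 | (1R)-4-methyl-1-{5-[(trimethylsilyl)ethynyl]furan-3-yl}pent-3-en-1-ol | CC(C)=CC[C@@H](O)c1coc(C#C[Si](C)(C)C)c1 | intermediate
13 | (1R)-1-(5-ethynylfuran-3-yl)-4-methylpent-3-en-1-ol | CC(C)=CC[C@@H](O)c1coc(C#C)c1 | intermediate
14 | (1R)-1-(5-ethynylfuran-3-yl)-4-methylpent-3-enyl 3-methylbutanoate | CC(C)=CC[C@@H](OC(=O)CC(C)C)c1coc(C#C)c1 | intermediate
15 | (E)-(2-bromovinyl)trimethylsilane | C[Si](C)(C)/C=C/Br | starting material
16 | hexacarbonylchromium | O=C=[Cr](=C=O)(=C=O)(=C=O)(=C=O)=C=O | starting material
17 | (E)-[2-(trimethylsilyl)vinyl]lithium | [Li]/C=C/[Si](C)(C)C | intermediate (not isolated)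
18 | lithium pentacarbonyl[(E)-3-(trimethylsilyl)acryloyl]chromate | [Li+].[O-]C(/C=C/[Si](C)(C)C)=[Cr](=C=O)(=C=O)(=C=O)(=C=O)=C=O | intermediate (not isolated)
19 | pentacarbonyl[(E)-1-methoxy-3-(trimethylsilyl)prop-2-enylidene]chromium | COC(/C=C/[Si](C)(C)C)=[Cr](=C=O)(=C=O)(=C=O)(=C=O)=C=O | intermediate
20 | (1R)-1-{5-[3-methoxy-6-oxo-5-(trimethylsilyl)cyclohexa-1,3-dien-1-yl]furan-3-yl}-4-methylpent-3-enyl 3-methylbutanoate (either configuration at the silyl-bearing ring carbon; held on a Cr(CO)3 fragment in the flask, drawn as the free ligand) | CC(C)=CC[C@@H](OC(=O)CC(C)C)c1coc(C2=CC(OC)=CC([Si](C)(C)C)C2=O)c1 | intermediate (not isolated)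
21 | (1R)-1-{5-[5-methoxy-2-(trimethylsilyloxy)phenyl]furan-3-yl}-4-methylpent-3-enyl 3-methylbutanoate | CC(C)=CC[C@@H](OC(=O)CC(C)C)c1coc(-c2cc(OC)ccc2O[Si](C)(C)C)c1 | intermediate
22 | (1R)-1-[5-(2-hydroxy-5-methoxyphenyl)furan-3-yl]-4-methylpent-3-enyl 3-methylbutanoate | CC(C)=CC[C@@H](OC(=O)CC(C)C)c1coc(-c2cc(OC)ccc2O)c1 | intermediate (not isolated)
23 | (1R)-1-[5-(3,6-dioxocyclohexa-1,4-dien-1-yl)furan-3-yl]-4-methylpent-3-enyl 3-methylbutanoate | CC(C)=CC[C@@H](OC(=O)CC(C)C)c1coc(C2=CC(=O)C=CC2=O)c1 | target

**Step count**

Total steps: 10. Longest linear sequence: 8 steps (steps 1, 2, 4, 5, 6, 7, 9, 10 from aldehyde 1); steps 3 and 8 are side branches.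

**Steps most likely to fail**

1. Step 9 (key step). What may go wrong:
- alkyne insertion with the opposite orientation;
- ring closure without CO insertion, giving five-membered products;
- proton instead of silyl migration in dienone 20, leaving silicon on the ring;
- oligomerisation of the ethynylfuran at 50 °C.

Fallback (the aryl–furan bond is made by cross-coupling in place of ring construction): it sets out from Weinreb amide 7 and rejoins the route at phenol 22. Commercial 3-bromofuran (Brc1ccoc1) would be lithiated with n-BuLi in THF at −78 °C to furan-3-yllithium F1. Acylation of this with 7 and a cold AcOH quench would give 1-(furan-3-yl)-4-methylpent-3-en-1-one F2. CBS reduction as in step 5 should give (1R)-1-(furan-3-yl)-4-methylpent-3-en-1-ol F3, and acylation as in step 7 would give (1R)-1-(furan-3-yl)-4-methylpent-3-enyl 3-methylbutanoate F4. Sterically controlled C–H borylation ([Ir(OMe)(cod)]2, 4,4'-di-tert-butyl-2,2'-bipyridine, B2pin2, hexane, rt) should take place at the furan α-position remote from the side chain. This would give (1R)-4-methyl-1-[5-(4,4,5,5-tetramethyl-1,3,2-dioxaborolan-2-yl)furan-3-yl]pent-3-enyl 3-methylbutanoate F5. Suzuki coupling of F5 with commercial 2-bromo-4-methoxyphenol (COc1ccc(O)c(Br)c1) using Pd(dppf)Cl2 and K3PO4 in dioxane/H2O at 60 °C would give phenol 22, this time isolated. It is then oxidised as in step 10 to 23.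

2. Step 10. What may go wrong:
- one-electron oxidation of the electron-rich 2-arylfuran or of the prenyl alkene by tetravalent cerium, in competition with oxidation of the methoxyphenol;
- acid-promoted ionisation of the furylic ester.

Fallback (two-electron oxidation through a quinone monoketal): it sets out from silyl ether 21 and rejoins the route at target 23. The silyl ether would be cleaved with citric acid in MeOH at rt and phenol 22 isolated. PhI(OAc)2 in MeOH at 0 °C should then give the quinone monoketal (1R)-1-[5-(3,3-dimethoxy-6-oxocyclohexa-1,4-dien-1-yl)furan-3-yl]-4-methylpent-3-enyl 3-methylbutanoate F6. Hydrolysis of the ketal with aqueous oxalic acid in THF at rt would give 23.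

3. Step 4. What may go wrong:
- proton transfer from the doubly activated α-methylene of amide 7 to the furyllithium, instead of addition;
- equilibration of the 3-furyllithium to the α-lithio isomer;
- migration of the alkene into conjugation during the quench.

Fallback (addition to an aldehyde, then oxidation): it sets out from bromide 4 and amide 7 and rejoins the route at ketone 10. Amide 7 would be reduced with i-Bu2AlH in THF at −78 °C to 4-methylpent-3-enal F7, which is used at once. Furyllithium 8, made from 4 as in step 4, would be added to F7 at −78 °C to give racemic 4-methyl-1-{5-[(trimethylsilyl)ethynyl]furan-3-yl}pent-3-en-1-ol F8. Dess–Martin periodinane with NaHCO3 in CH2Cl2 would oxidise F8 to ketone 10 without moving the alkene, and the CBS reduction of step 5 then sets the stereocentre as planned.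

**Further compounds**

F1 | step 9 | furan-3-yllithium | [Li]c1ccoc1
F2 | step 9 | 1-(furan-3-yl)-4-methylpent-3-en-1-one | CC(C)=CCC(=O)c1ccoc1
F3 | step 9 | (1R)-1-(furan-3-yl)-4-methylpent-3-en-1-ol | CC(C)=CC[C@@H](O)c1ccoc1
F4 | step 9 | (1R)-1-(furan-3-yl)-4-methylpent-3-enyl 3-methylbutanoate | CC(C)=CC[C@@H](OC(=O)CC(C)C)c1ccoc1
F5 | step 9 | (1R)-4-methyl-1-[5-(4,4,5,5-tetramethyl-1,3,2-dioxaborolan-2-yl)furan-3-yl]pent-3-enyl 3-methylbutanoate | CC(C)=CC[C@@H](OC(=O)CC(C)C)c1coc(B2OC(C)(C)C(C)(C)O2)c1
F6 | step 10 | (1R)-1-[5-(3,3-dimethoxy-6-oxocyclohexa-1,4-dien-1-yl)furan-3-yl]-4-methylpent-3-enyl 3-methylbutanoate | CC(C)=CC[C@@H](OC(=O)CC(C)C)c1coc(C2=CC(OC)(OC)C=CC2=O)c1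
F7 | step 4 | 4-methylpent-3-enal | CC(C)=CCC=O
F8 | step 4 | 4-methyl-1-{5-[(trimethylsilyl)ethynyl]furan-3-yl}pent-3-en-1-ol (racemic) | CC(C)=CCC(O)c1coc(C#C[Si](C)(C)C)c1
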